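**Retrosynthetic overview**

- Feature: in ring C, C4 is an isolated carbonyl carbon. It sits between C4a, which is C2 of a mirror-symmetric 5-methoxyresorcinol (ring A, OH on both neighbouring carbons), and the C3=C2 pair, which has the oxidation level of the two carbons of a ring-B arylacetylene.
- Endgame disconnections: the three MOM ethers (5-O, 2'-O, 5'-O), then the C3–CH2 bond of the prenyl group (Stille coupling), then C3–I (carbonyl-directed lithiation of C3–H).
- Key disconnection: ring C is cut at C4a–C4, C4–C3 and O1–C2 into 2-iodo-5-methoxybenzene-1,3-diol, CO and 1-ethynyl-4-methoxy-2,5-bis(methoxymethoxy)benzene.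
- Fragments: the iodoresorcinol comes from 5-methoxyresorcinol (bis-MOM ether, lithiation between the oxygens, I2, acid-free MOM removal). The alkyne comes from 2-methoxyhydroquinone (bis-MOM ether, iodination para to OMe, Sonogashira coupling, desilylation).
- Ring order: rings A and B are bought with the starting materials; the pyranone ring C is the only ring formed, in step 8.

Key step: step 8

Remark on the chemistry: the target has no stereocentre, and its only acyclic C=C carries two identical methyl groups. It is therefore achiral and has no E/Z isomer, so no stereocontrol is needed.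

**Route**

Step 1
Reactants: 1 5-methoxyresorcinol
Product: 2 1-methoxy-3,5-bis(methoxymethoxy)benzene
Conditions: MOMCl (2.5 equiv), i-Pr2NEt (3 equiv), CH2Cl2, 0 °C to rt, argon
Reagents that add atoms: chloromethyl methyl ether (MOMCl), COCCl
Why: Williamson-type O-alkylation of both equivalent phenols under a mild amine base should give the bis-acetal, whose OMOM groups then direct the lithiation.

Step 2
Reactants: 2 1-methoxy-3,5-bis(methoxymethoxy)benzene
Product: 4 2-iodo-5-methoxy-1,3-bis(methoxymethoxy)benzene, via aryllithium 3 (not isolated)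
Conditions: n-BuLi (1.1 equiv), THF, 0 °C; then I2 (1.2 equiv), THF, −78 °C to rt
Reagents that add atoms: iodine, II
Why: Directed ortho-metalation should remove the C–H between the two chelating OMOM groups in preference to the sites between OMOM and OMe, and iodinolysis of the aryllithium fixes iodine on the symmetry axis.

Step 3
Reactants: 4 2-iodo-5-methoxy-1,3-bis(methoxymethoxy)benzene
Product: 6 2-iodo-5-methoxybenzene-1,3-diol, via bis(trimethylsilyl) ether 5 (not isolated)
Conditions: TMSOTf (4 equiv), 2,2'-bipyridyl (6 equiv), MeCN, 0 °C to rt; then H2O, rt; product kept cold and dark and used promptly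
Reagents that add atoms: none
Why: Silyl triflate/bipyridyl cleavage of aryl MOM ethers runs through the aryl TMS ethers and water in a buffered, non-protic medium, and so avoids the ipso-protonation at C–I by which 2-iodoresorcinols lose or shift iodine in mineral acid.

Step 4
Reactants: 7 2-methoxyhydroquinone
Product: 8 2-methoxy-1,4-bis(methoxymethoxy)benzene
Conditions: MOMCl (2.5 equiv), i-Pr2NEt (3 equiv), CH2Cl2, 0 °C to rt, argon
Reagents that add atoms: chloromethyl methyl ether (MOMCl), COCCl
Why: Williamson-type O-alkylation of both phenols should proceed cleanly, and the inert atmosphere with a non-oxidising amine base keeps the hydroquinone from going to the quinone.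

Step 5
Reactants: 8 2-methoxy-1,4-bis(methoxymethoxy)benzene
Product: 9 1-iodo-4-methoxy-2,5-bis(methoxymethoxy)benzene
Conditions: NIS (1.05 equiv), MeCN, rt, dark
Reagents that add atoms: N-iodosuccinimide, O=C1CCC(=O)N1I
Why: Electrophilic aromatic iodination of a 1,2,4-trialkoxybenzene should go to the one unhindered carbon that is para to OMe and ortho to an OMOM group, and neutral NIS leaves the acetals intact.

Step 6
Reactants: 9 1-iodo-4-methoxy-2,5-bis(methoxymethoxy)benzene; 10 trimethylsilylacetylene
Product: 11 {[4-methoxy-2,5-bis(methoxymethoxy)phenyl]ethynyl}trimethylsilane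
Conditions: PdCl2(PPh3)2 (3 mol %), CuI (5 mol %), Et3N–THF, 50 °C, argon
Reagents that add atoms: trimethylsilylacetylene (10), C#C[Si](C)(C)C
Why: Sonogashira coupling of an aryl iodide with a terminal alkyne tolerates the ether and acetal groups, and the silyl cap prevents double coupling.

Step 7
Reactants: 11 {[4-methoxy-2,5-bis(methoxymethoxy)phenyl]ethynyl}trimethylsilane
Product: 12 1-ethynyl-4-methoxy-2,5-bis(methoxymethoxy)benzene
Conditions: K2CO3 (0.2 equiv), MeOH, rt
Reagents that add atoms: none
Why: Base-catalysed methanolysis of the alkynyl C–Si bond (protodesilylation) should free the terminal alkyne without touching the base-stable MOM ethers.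

Step 8
Reactants: 6 2-iodo-5-methoxybenzene-1,3-diol; 12 1-ethynyl-4-methoxy-2,5-bis(methoxymethoxy)benzene; 13 carbon monoxide
Product: 16 5-hydroxy-7,4'-dimethoxy-2',5'-bis(methoxymethoxy)flavone, via ynone 14 (not isolated), via enaminone 15 (not isolated)
Conditions: PdCl2(dppf) (5 mol %), degassed Et2NH (solvent), CO (20 bar), 100 °C, autoclave, no copper salt
Reagents that add atoms: carbon monoxide (13), [C-]#[O+]
Why: Pd(0) adds oxidatively to the C–I bond of 6, CO inserts to give the 2,6-dihydroxy-4-methoxybenzoyl-palladium species, and the alkynyl group of 12 (deprotonated by the amine at Pd) is coupled to it, which gives ynone 14 with the C4a–C4 and C4–C3 bonds. Et2NH then adds to the alkyne carbon that bears ring B to give the push-pull enaminone 15, and an ortho-phenol attacks this same carbon and expels the amine (addition-elimination), which makes O1–C2. The closest known reaction type is the carbonylative Sonogashira coupling-cyclisation of 2-iodophenols with terminal alkynes in a secondary amine, of which the di-ortho-oxygenated iodide 6 is a hindered and electron-rich member. Ring C closes in a formal 6-endo mode, because in 15 only the amine-bearing carbon is electrophilic, so the 5-exo attack at the carbon next to the carbonyl that leads to an aurone is shut off. The step needs CO uptake ahead of direct alkynylation (which would end in a benzofuran) and ahead of amide formation; 20 bar of CO, the absence of copper, the fast migration of an electron-rich aryl group to CO and the shielding of the acyl carbon by two ortho oxygens should secure this. No regiocontrol in ring A is needed, since the mirror plane through C2 and C5 of 6 makes both hydroxyls equivalent and the unused one ends as the chelated 5-OH, and no stereocentre is formed.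

Step 9
Reactants: 16 5-hydroxy-7,4'-dimethoxy-2',5'-bis(methoxymethoxy)flavone
Product: 18 7,4'-dimethoxy-5,2',5'-tris(methoxymethoxy)flavone, via sodium phenoxide 17 (not isolated)
Conditions: NaH (1.5 equiv), THF–DMF, 0 °C; then MOMCl (1.5 equiv), 0 °C to rt
Reagents that add atoms: chloromethyl methyl ether (MOMCl), COCCl
Why: The 5-OH is hydrogen-bonded to C4=O and inert to amine bases, so full deprotonation with NaH followed by Williamson O-alkylation is used to remove the only acidic proton before the metalation.

Step 10
Reactants: 18 7,4'-dimethoxy-5,2',5'-tris(methoxymethoxy)flavone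
Product: 20 3-iodo-7,4'-dimethoxy-5,2',5'-tris(methoxymethoxy)flavone, via 3-lithioflavone 19 (not isolated)
Conditions: LDA (1.3 equiv, commercial solution), THF, −78 °C; then I2 (1.5 equiv), THF, −78 °C
Reagents that add atoms: iodine, II
Why: Carbonyl-directed vinylic lithiation of flavones at C3 with a hindered lithium amide is known chemistry, because LDA at −78 °C is too weak to metalate the aryl ether C–H bonds and too bulky to add at C2, and iodinolysis traps the anion before it can open the ring.

Step 11
Reactants: 20 3-iodo-7,4'-dimethoxy-5,2',5'-tris(methoxymethoxy)flavone; 21 tributyl(3-methylbut-2-en-1-yl)stannane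
Product: 22 7,4'-dimethoxy-5,2',5'-tris(methoxymethoxy)-3-(3-methylbut-2-en-1-yl)flavone
Conditions: Pd(PPh3)4 (10 mol %), degassed DMF, 90 °C
Reagents that add atoms: tributyl(3-methylbut-2-en-1-yl)stannane (21), CCCC[Sn](CCCC)(CCCC)CC=C(C)C
Why: Migita–Kosugi–Stille coupling of the α-iodoenone-type iodide should give the linear prenyl group, because the sigma/pi-prenyl palladium intermediate forms the C–C bond at its unsubstituted CH2 terminus.

Step 12
Reactants: 22 7,4'-dimethoxy-5,2',5'-tris(methoxymethoxy)-3-(3-methylbut-2-en-1-yl)flavone
Product: 23 artoindonesianin Q (5,2',5'-trihydroxy-7,4'-dimethoxy-3-prenylflavone)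
Conditions: HCl (0.5 M in MeOH), 40 °C, argon, degassed solvent
Reagents that add atoms: none
Why: Acid-catalysed transacetalisation to methanol should remove all three aryl MOM groups under mild conditions, because no phenol lies within five- or six-ring reach of the prenyl alkene (closure from 2'-OH would be eight-membered) and exclusion of air protects the hydroquinone ring B.

**Compound list**

1 | 5-methoxyresorcinol | COc1cc(O)cc(O)c1 | starting material
2 | 1-methoxy-3,5-bis(methoxymethoxy)benzene | COCOc1cc(OC)cc(OCOC)c1 | intermediate
3 | [4-methoxy-2,6-bis(methoxymethoxy)phenyl]lithium | [Li]c1c(OCOC)cc(OC)cc1OCOC | intermediate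
4 | 2-iodo-5-methoxy-1,3-bis(methoxymethoxy)benzene | COCOc1cc(OC)cc(OCOC)c1I | intermediate
5 | 2-iodo-5-methoxy-1,3-bis(trimethylsilyloxy)benzene | COc1cc(O[Si](C)(C)C)c(I)c(O[Si](C)(C)C)c1 | intermediate
6 | 2-iodo-5-methoxybenzene-1,3-diol | COc1cc(O)c(I)c(O)c1 | intermediate
7 | 2-methoxyhydroquinone | COc1cc(O)ccc1O | starting material
8 | 2-methoxy-1,4-bis(methoxymethoxy)benzene | COCOc1ccc(OCOC)c(OC)c1 | intermediate
9 | 1-iodo-4-methoxy-2,5-bis(methoxymethoxy)benzene | COCOc1cc(OC)c(OCOC)cc1I | intermediate
10 | trimethylsilylacetylene | C#C[Si](C)(C)C | starting material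
11 | {[4-methoxy-2,5-bis(methoxymethoxy)phenyl]ethynyl}trimethylsilane | COCOc1cc(OC)c(OCOC)cc1C#C[Si](C)(C)C | intermediate
12 | 1-ethynyl-4-methoxy-2,5-bis(methoxymethoxy)benzene | COCOc1cc(OC)c(OCOC)cc1C#C | intermediate
13 | carbon monoxide | [C-]#[O+] | starting material
14 | 1-(2,6-dihydroxy-4-methoxyphenyl)-3-[4-methoxy-2,5-bis(methoxymethoxy)phenyl]prop-2-yn-1-one | COc1cc(O)c(C(=O)C#Cc2cc(OCOC)c(OC)cc2OCOC)c(O)c1 | intermediate
15 | (E)-3-(diethylamino)-1-(2,6-dihydroxy-4-methoxyphenyl)-3-[4-methoxy-2,5-bis(methoxymethoxy)phenyl]prop-2-en-1-one (push-pull alkene, geometry labile, drawn E) | CCN(CC)/C(=C/C(=O)c1c(O)cc(OC)cc1O)c1cc(OCOC)c(OC)cc1OCOC | intermediate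
16 | 5-hydroxy-7-methoxy-2-[4-methoxy-2,5-bis(methoxymethoxy)phenyl]-4H-chromen-4-one | COc1cc(O)c2c(=O)cc(-c3cc(OCOC)c(OC)cc3OCOC)oc2c1 | intermediate
17 | sodium 5-phenoxide of 16 | [Na+].COc1cc([O-])c2c(=O)cc(-c3cc(OCOC)c(OC)cc3OCOC)oc2c1 | intermediate
18 | 7-methoxy-5-(methoxymethoxy)-2-[4-methoxy-2,5-bis(methoxymethoxy)phenyl]-4H-chromen-4-one | COc1cc(OCOC)c2c(=O)cc(-c3cc(OCOC)c(OC)cc3OCOC)oc2c1 | intermediate
19 | 3-lithio derivative of 18 | COc1cc(OCOC)c2c(=O)c([Li])c(-c3cc(OCOC)c(OC)cc3OCOC)oc2c1 | intermediate
20 | 3-iodo-7-methoxy-5-(methoxymethoxy)-2-[4-methoxy-2,5-bis(methoxymethoxy)phenyl]-4H-chromen-4-one | COc1cc(OCOC)c2c(=O)c(I)c(-c3cc(OCOC)c(OC)cc3OCOC)oc2c1 | intermediate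
21 | tributyl(3-methylbut-2-en-1-yl)stannane | CCCC[Sn](CCCC)(CCCC)CC=C(C)C | starting material
22 | 7-methoxy-5-(methoxymethoxy)-2-[4-methoxy-2,5-bis(methoxymethoxy)phenyl]-3-(3-methylbut-2-en-1-yl)-4H-chromen-4-one | COc1cc(OCOC)c2c(=O)c(CC=C(C)C)c(-c3cc(OCOC)c(OC)cc3OCOC)oc2c1 | intermediate
23 | artoindonesianin Q, 2-(2,5-dihydroxy-4-methoxyphenyl)-5-hydroxy-7-methoxy-3-(3-methylbut-2-en-1-yl)-4H-chromen-4-one | COc1cc(O)c2c(=O)c(CC=C(C)C)c(-c3cc(O)c(OC)cc3O)oc2c1 | target

**Step count**

Total step count: 12.
Longest linear sequence: 9 steps (7 to 23, steps 4 to 12). The ring-A branch (steps 1 to 3) joins at step 8.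

**The three steps most likely to fail**

Risk 1 (step 8). Oxidative addition into an iodide flanked by two hydroxyls and fed by three oxygen donors may be slow. Three processes could then outrun the wanted sequence:
- reductive loss of iodine from the ring;
- capture of the acyl-palladium by diethylamine;
- alkynylation without CO uptake.

The fallback forms the same three bonds one after the other, without palladium or CO. It sets out from 2 and 12.
- Aryllithium 3, made as in step 2, is quenched with DMF to give 4-methoxy-2,6-bis(methoxymethoxy)benzaldehyde F1.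
- The lithium acetylide of 12 (n-BuLi, THF, −78 °C) adds to it to give racemic 1-[4-methoxy-2,6-bis(methoxymethoxy)phenyl]-3-[4-methoxy-2,5-bis(methoxymethoxy)phenyl]prop-2-yn-1-ol F2.
- MnO2 in CH2Cl2 oxidises this doubly activated alcohol to the tetra-MOM ynone F3.
- Et2NH in EtOH adds in Michael fashion to give the tetra-MOM enaminone F4.
- Methanolic HCl (more than one equivalent) removes all four MOM groups, and a freed ring-A phenol closes on the protonated enaminone carbon with loss of the amine. This gives 5,2',5'-trihydroxy-7,4'-dimethoxyflavone F5. The 2'-OH cannot compete at that carbon, because it would form a four-membered ring.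
- MOMCl/NaH in THF–DMF under argon puts three MOM groups back, and the route is rejoined at 18.

Risk 2 (step 10). Three things may go wrong:
- the 3-lithio species may expel the ring oxygen by anti β-elimination and open the pyranone;
- metalation next to an OMOM group may compete;
- the amide may add at C2.

The fallback drops both the lithium species and the iodide, and reverses the polarity of the coupling. It sets out from 18. Carbonyl-directed zincation with the hindered zinc amide TMPZnCl·LiCl (THF, rt), a metalation known for chromones, should give the covalent and non-eliminating 3-(chlorozincio)flavone F6. A Negishi-type Pd(PPh3)4-catalysed allylation with prenyl bromide follows. It forms the bond at the CH2 terminus of the π-prenyl palladium intermediate and returns to the route at 22, bypassing 20.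

Risk 3 (step 11). Transfer of the prenyl group may occur with allylic transposition, forming the bond at the tertiary terminus. Transmetalation at an iodide wedged between the carbonyl and an ortho-substituted aryl group may also be slow enough for reductive deiodination to compete.

The fallback separates C–C bond formation from the installation of the gem-dimethyl terminus. It sets out from 20. Stille coupling with allyltributylstannane, whose two termini are equivalent, gives the 3-allylflavone F7. Olefin cross-metathesis with excess 2-methyl-2-butene (second-generation NHC–ruthenium benzylidene catalyst, CH2Cl2, 40 °C) then converts the allyl into the prenyl group and returns to the route at 22.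

**Further compounds**

F1 | step 8 | 4-methoxy-2,6-bis(methoxymethoxy)benzaldehyde | COCOc1cc(OC)cc(OCOC)c1C=O
F2 | step 8 | rac-1-[4-methoxy-2,6-bis(methoxymethoxy)phenyl]-3-[4-methoxy-2,5-bis(methoxymethoxy)phenyl]prop-2-yn-1-ol | COCOc1cc(OC)cc(OCOC)c1C(O)C#Cc1cc(OCOC)c(OC)cc1OCOC
F3 | step 8 | 1-[4-methoxy-2,6-bis(methoxymethoxy)phenyl]-3-[4-methoxy-2,5-bis(methoxymethoxy)phenyl]prop-2-yn-1-one | COCOc1cc(OC)cc(OCOC)c1C(=O)C#Cc1cc(OCOC)c(OC)cc1OCOC
F4 | step 8 | (E)-3-(diethylamino)-1-[4-methoxy-2,6-bis(methoxymethoxy)phenyl]-3-[4-methoxy-2,5-bis(methoxymethoxy)phenyl]prop-2-en-1-one | CCN(CC)/C(=C/C(=O)c1c(OCOC)cc(OC)cc1OCOC)c1cc(OCOC)c(OC)cc1OCOC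
F5 | step 8 | 5,2',5'-trihydroxy-7,4'-dimethoxyflavone | COc1cc(O)c2c(=O)cc(-c3cc(O)c(OC)cc3O)oc2c1
F6 | step 10 | 3-(chlorozincio)-7,4'-dimethoxy-5,2',5'-tris(methoxymethoxy)flavone | COc1cc(OCOC)c2c(=O)c([Zn]Cl)c(-c3cc(OCOC)c(OC)cc3OCOC)oc2c1
F7 | step 11 | 3-allyl-7,4'-dimethoxy-5,2',5'-tris(methoxymethoxy)flavone | COc1cc(OCOC)c2c(=O)c(CC=C)c(-c3cc(OCOC)c(OC)cc3OCOC)oc2c1
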